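Working atom numbers (used for all intermediates): ring atoms C1–C11 in the order of the target SMILES. C1 = senecioate carbinol, C2 = CH2, C3 = isovalerate carbinol, C4 = C(CH3)2, C5, C6, C7 = ketone, C8 = CH, C9 = C(CH3), C10, C11 = C(CH3). Compound numbers are plain numbers (1–30).

## Analysis of the target

Compound 30 is a longipinane-type diester, a tricyclo[5.4.0.0^2,8]undecene. A cyclobutane (C5–C6–C11–C10) is bridged across both diagonals: C6/C10 by the enone unit C7(=O)–C8=C9(CH3), and C5/C11 by the chain C4(CH3)2–C3–C2–C1, which creates two seven-membered rings. Of the six stereocentres, C5, C6, C10 and C11 are locked as one set by the cage, so only their absolute sense is open; in the working numbering the target is 1R,3R,5S,6R,10R,11R. The two carbinols are the free stereocentres: the C1 oxygen is anti to C10 about the C1–C11 bond, and the C3 oxygen is trans to it across C2 (a 1,3-anti pattern). Sensitive points are the two different esters on hindered neopentyl carbinols, the enone, the strained four-membered ring, and, in intermediates, any β-hydroxy ketone across the quaternary C11 or across C2 (retro-aldol). The difficulty lies in the quaternary C11, which is part of all three rings and carries the oxygenated C1, and in telling two very similar secondary alcohols apart while fixing the absolute configuration. The route rests on the sequence C10–C11–C1(O): if C11–C1 is an epoxide and C10 is the external carbon of a C5–C6–C10 cyclopropane with a silyloxy group on C6, a shift of the C6–C10 bond to C11 makes the C10–C11 bond, the cyclobutane, the second seven-membered ring and the C1 carbinol in one event.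

## Retrosynthetic reasoning

**C3 ester.** The isovalerate C–O acyl bond of 30 is cut first, giving alcohol 28 and acid chloride 29. Putting this ester on last means the two oxygens never have to be told apart by a reagent: only one hydroxyl is free at that point.

**C1 acyl group and C3–H together.** In 28 the O1–acyl bond and the C3–H bond are cut in one operation, giving β-hydroxy ketone 26 and aldehyde 27. The forward reaction has to deliver hydride to C3 from the face of the C1 oxygen, which makes the 1,3-anti diol, and leave the aldehyde as the ester on O1. That solves both the C3 configuration and the differentiation of the two alcohols.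

**Enone ring.** 26 is traced through its silyl ether 25 to homoallylic alcohol 23, and there the C7–C8 bond is cut, giving aldehyde 22. The cut is made here because in 22 the formyl group on C6 and the isopropenyl group on C10 are both held on the same side of the cyclobutane, ready for a six-membered carbonyl-ene closure. Two acetyl groups on C6 and C10 would close by aldol in either direction, so the two carbons are given different chain lengths (one carbon on C6, three on C10).

**Side arms.** 22 comes from enol ether 21 (the C6=C7 bond is a one-carbon olefination of a ketone), and the isopropenyl group of 21 comes, through methyl ketone 20 and amide 19, from the ester of 18. This leads back to silyl ether 17 and cyclobutanone 16, in which C6 is a ketone and C10 carries an ester.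

**Key disconnection.** In 16 the C10–C11 bond is cut and C10 is reconnected to C6, giving epoxide 15. The forward step is a Lewis-acid-triggered 1,2-shift that turns cyclopropane into cyclobutanone. It has to move the external C6–C10 bond (not the ring-fusion bond C5–C6) and open the epoxide with inversion at C11.

**Epoxide and cyclopropane.** The epoxide oxygen of 15 is removed to give alkene 14; the forward oxidation must come from the face opposite C10. Cutting C5–C10 and C6–C10 of 14 gives silyloxydiene 12 and diazo ester 13. This is the only step where absolute configuration is introduced, by a chiral copper carbenoid.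

**Seven-membered ring oxidation pattern.** 12 is the kinetic dienol ether of enone 11. 11 is traced through enol ether 10, ketone 9 and alcohol 8 to alkene 6, the ketal of cycloheptenone 4 with diol 5. These steps only move oxygen onto C6 and unsaturation to C11=C1; C3 is ketalised at the start, while it is the only carbonyl.

**(4+3) cycloaddition.** In 4 the bonds C4–C5 and C1–C2 are cut, giving the allyl-cation precursor 2 (from bromoketone 1) and diene 3. A diene already oxygenated at C6 was considered and rejected: its enol-ether terminus C5 would be the more nucleophilic end and would bond to the unsubstituted cation terminus, placing the gem-dimethyl carbon next to C1. With 3 the methyl-bearing end is the nucleophilic one, which gives the required C4–C5 connection.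

## Alternatives that were turned down

Alternative 1: Cut C1–C11, so that the seven-membered ring is closed last on a complete bicyclo[3.1.1]heptenone.
- Forward key step: Fe(acac)3 and PhSiH3 would transfer a hydrogen atom to the exocyclic C11 methylene of the enone A1, whose C5 carries the chain C4(CH3)2–C3(=O)–C2H=C1H–OPMB. The tertiary C11 radical would add to C1 (7-endo) and give the tricyclic ketone A2.
- For: the enone ring and the cyclobutane are present from the start, so no one-carbon homologation and no ene closure are needed. The quaternary centre is made under neutral conditions. A2 has the same C1–O/C3=O pattern that the endgame here uses. After the key step this alternative is shorter and therefore stronger.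
- Against: C1 is created by radical attack on a flexible β-alkoxy enone, and only the conformation of the forming ring decides its configuration. The alkoxy-bearing carbon is a hindered, electronically poor acceptor for a nucleophilic tertiary radical, so plain reduction of the alkene competes with a slow 7-endo closure. A1 itself, an enantiopure cis-1,3-disubstituted methylenecyclobutane with a quaternary carbon on C5, still has to be made, which moves the difficulty of the four-membered ring into its preparation.
- Comparison: the chosen strategy gives up the shorter endgame. In its place it offers a stereospecific link between C1 and C11 (epoxide configuration transferred by an anti 1,2-shift) and builds the cyclobutane in the same step.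

Alternative 2: Cut C5–C6 and C10–C11, taking the cyclobutane apart into a ketene (C5=C10) and the C6=C11 alkene of an open farnesane-type chain.
- Forward key step: Et3N removes HCl from the dienoyl chloride A3 across C5/C8, and the vinylketene unit adds intramolecularly across C6=C11 to give the bicyclo[3.1.1]heptenone A4.
- For: this is the shortest way to the cyclobutane and the six-membered ring: two bonds, two rings and the ring stereocentres in one step from an acyclic precursor. The reaction type is well established for pinane-type skeletons. In step count up to the bicyclic core it is clearly stronger than the chosen route.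
- Against: in A4 the carbon C5 is a ketone and is not yet bonded to C4. The seven-membered ring therefore still needs a C4–C5 bond to a hindered cyclobutanone, then removal of the C5 oxygen with control of the C5 configuration. C7 is a methylene that must be oxidised late. The C1 stereocentre lies outside the reacting system and could steer the facial selectivity only through allylic strain, so the C1/C11 relationship is uncertain. Deprotonation can also occur at the C9 methyl instead of C8.
- Comparison: the chosen strategy is longer, but it has the seven-membered ring closed before the cyclobutane is made and fixes C1 against C11 by mechanism, not by a remote stereocentre.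

Alternative 3: Cut C1–C2 and C2–C3, removing C2 and treating the seven-membered bridge as a ring-enlarged acyloin.
- Forward key step: Et2Zn and CH2I2 would methylenate the C1=C3 double bond of the bis(trimethylsilyloxy)alkene A5, and FeCl3 or mild acid would cleave the former C1–C3 bond, inserting C2 and giving the 1,3-diketone A6.
- For: ring enlargement of acyloin-derived bis-silyl enol ethers to 1,3-diones is dependable. Both bridge oxygens arrive together, and the tricyclic carbon skeleton with the C8=C9 alkene is complete in A6. For building the C1–C3 bridge alone it is at least as strong as the chosen route.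
- Against: A6 has two nearly equivalent ketones, each flanked by a quaternary carbon. Two diastereoselective reductions and the attachment of two different acyl groups would have no handle, while the target needs C1 and C3 different and trans. C7 must still be oxidised in the presence of the esters. A5 needs an acyloin closure between two esters on quaternary carbons attached to a preformed cyclobutane, which again postpones the synthesis of the four-membered ring.
- Comparison: the chosen strategy delivers C1 as a single configured alcohol next to a masked C3 ketone. That arrangement lets one Evans–Tishchenko step set C3 and distinguish the two oxygens.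

Key step: step 11

## Route

Assumptions:
- Compounds 1, 3, 5, 13, 27 and 29 are bought.
- Compounds 7–9 are racemic; their stereocentres are removed by step 7.
- The enol-ether geometry of 18–21 and the C7 carbinol configuration of 23 are left open, because both elements are erased later.
- The endo diastereomer formed beside 14 is taken to be separable by chromatography.

Step 1
Reactants: 1 3-bromo-3-methylbutan-2-one
Product: 2 [(3-bromo-3-methylbut-1-en-2-yl)oxy]trimethylsilane
Conditions: LiN(i-Pr)2, Me3SiCl (in-situ quench), THF, −78 °C
Reagents that add atoms: chlorotrimethylsilane, C[Si](C)(C)Cl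
Why: Only the acetyl methyl has α-hydrogens, so kinetic deprotonation with in-situ O-silylation gives the 2-silyloxyallyl bromide; trapping at −78 °C keeps the α-bromo enolate from Favorskii-type closure.

Step 2
Reactants: 2 [(3-bromo-3-methylbut-1-en-2-yl)oxy]trimethylsilane; 3 isoprene (2-methylbuta-1,3-diene)
Product: 4 2,2,5-trimethylcyclohept-4-en-1-one (karahanaenone)
Conditions: ZnCl2 (0.3 equiv), 3 (5 equiv), CH2Cl2, −20 °C → rt; aq. NaHCO3
Reagents that add atoms: none
Why: ZnCl2 ionises the tertiary allylic bromide to the 1,1-dimethyl-2-silyloxyallyl cation, which adds to the s-cis diene in a (4+3) cycloaddition; the methyl-bearing, more nucleophilic diene terminus bonds to the unsubstituted cation terminus and the CMe2 terminus closes onto the vinyl CH2, which puts the gem-dimethyl carbon next to the future C5 and the ring methyl on the future C11; loss of the silyl group gives the ketone.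

Step 3
Reactants: 4 2,2,5-trimethylcyclohept-4-en-1-one; 5 ethane-1,2-diol
Product: 6 6,6,9-trimethyl-1,4-dioxaspiro[4.6]undec-8-ene
Conditions: 5 (5 equiv), TsOH·H2O (cat.), benzene, reflux, Dean–Stark
Reagents that add atoms: none
Why: Acid-catalysed ketalisation with azeotropic removal of water; the ketone is the only carbonyl, and the isolated trisubstituted alkene has no conjugating partner to migrate to.

Step 4
Reactants: 6 6,6,9-trimethyl-1,4-dioxaspiro[4.6]undec-8-ene
Product: 8 6,6,9-trimethyl-1,4-dioxaspiro[4.6]undecan-8-ol (racemic trans), via B-alkyl-9-borabicyclo[3.3.1]nonane 7 (not isolated)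
Conditions: 9-BBN, THF, 60 °C; then NaOH, H2O2, 0 °C → rt
Reagents that add atoms: 9-borabicyclo[3.3.1]nonane, [H]B1C2CCCC1CCC2 (atoms kept only in 7); hydrogen peroxide, OO
Why: Hydroboration–oxidation: boron adds to the less substituted alkene carbon (future C6) and oxidation with retention gives the secondary alcohol; syn addition makes the racemic trans isomer, whose stereocentres are erased in steps 5 to 7.

Step 5
Reactants: 8 6,6,9-trimethyl-1,4-dioxaspiro[4.6]undecan-8-ol
Product: 9 6,6,9-trimethyl-1,4-dioxaspiro[4.6]undecan-8-one (racemic)
Conditions: n-Pr4NRuO4 (5 mol%), NMO, 4 Å MS, CH2Cl2, rt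
Reagents that add atoms: none
Why: Ley–Griffith oxidation of a secondary alcohol to the ketone under neutral conditions that leave the dioxolane alone.

Step 6
Reactants: 9 6,6,9-trimethyl-1,4-dioxaspiro[4.6]undecan-8-one
Product: 10 trimethyl[(6,6,9-trimethyl-1,4-dioxaspiro[4.6]undec-8-en-8-yl)oxy]silane
Conditions: Me3SiCl, NaI, Et3N, MeCN, rt
Reagents that add atoms: chlorotrimethylsilane, C[Si](C)(C)Cl
Why: Silylation under equilibrating conditions (Me3SiI formed in situ, amine base) gives the more substituted enol ether toward the methyl-bearing carbon; any isomer toward C5 cannot be dehydrogenated in step 7 because C4 is quaternary, and returns to 9.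

Step 7
Reactants: 10 trimethyl[(6,6,9-trimethyl-1,4-dioxaspiro[4.6]undec-8-en-8-yl)oxy]silane
Product: 11 6,6,9-trimethyl-1,4-dioxaspiro[4.6]undec-9-en-8-one
Conditions: Pd(OAc)2 (1.05 equiv), MeCN, rt
Reagents that add atoms: none
Why: Saegusa–Ito oxidation: the oxa-π-allyl palladium species at C11 undergoes β-hydride elimination toward the ring CH2 (C1) and gives the conjugated endocyclic enone.

Step 8
Reactants: 11 6,6,9-trimethyl-1,4-dioxaspiro[4.6]undec-9-en-8-one
Product: 12 tert-butyldimethyl[(6,6,9-trimethyl-1,4-dioxaspiro[4.6]undeca-7,9-dien-8-yl)oxy]silane
Conditions: LiN(i-Pr)2, THF, −78 °C; then t-BuMe2SiCl, HMPA, −78 °C → rt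
Reagents that add atoms: tert-butyl(chloro)dimethylsilane, CC(C)(C)[Si](C)(C)Cl
Why: Kinetic deprotonation of the enone at the α′ CH2 (C5, the only α′ position) and O-silylation give the cross-conjugated 2-silyloxy-1,3-diene; γ-deprotonation is slower at −78 °C.

Step 9
Reactants: 12 tert-butyldimethyl[(6,6,9-trimethyl-1,4-dioxaspiro[4.6]undeca-7,9-dien-8-yl)oxy]silane; 13 ethyl diazoacetate
Product: 14 ethyl (1R,7R,8S)-1-[(tert-butyldimethylsilyl)oxy]-2,6,6-trimethylspiro[bicyclo[5.1.0]oct-2-ene-5,2'-[1,3]dioxolane]-8-carboxylate (8-exo ester)
Conditions: CuOTf·0.5C6H6 (5 mol%), (R,R)-t-Bu-box [2,2'-(propane-2,2-diyl)bis((4R)-4-tert-butyl-4,5-dihydrooxazole)] (6 mol%), 13 (3 equiv, slow addition), CH2Cl2, rt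
Reagents that add atoms: none
Why: Asymmetric copper-carbenoid cyclopropanation of a silyl enol ether: the electrophilic carbenoid should select the electron-rich enol-ether bond C5=C6 over the unactivated C11=C1 bond, the ester prefers the exo position, and the ligand fixes the carbene face; the (R,R)-ligand is chosen because the (S,S)-ligand gives the R ester carbon with styrene-type alkenes and C10 must be S here, which with exo addition sets C5 and C6 as drawn; the endo isomer, which would lead into the enantiomeric series, is removed by chromatography.

Step 10
Reactants: 14 ethyl (1R,7R,8S)-1-[(tert-butyldimethylsilyl)oxy]-2,6,6-trimethylspiro[bicyclo[5.1.0]oct-2-ene-5,2'-[1,3]dioxolane]-8-carboxylate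
Product: 15 the 2,3-epoxide of 14 (C11–C1 epoxide; oxygen on the face opposite the cyclopropane carbon C10, the same face as the silyloxy group; 8-exo ester)
Conditions: dimethyldioxirane (acetone solution, 1.2 equiv), CH2Cl2, −40 → 0 °C; used crude
Reagents that add atoms: dimethyldioxirane, CC1(C)OO1
Why: Epoxidation of the only alkene by a neutral oxygen-transfer reagent, so neither the ketal nor the siloxycyclopropane is opened; C10 and its endo hydrogen sit almost perpendicular under C11 on one face while the silyloxy group lies near the alkene plane, so oxygen should arrive anti to the cyclopropane, which sets C11 and C1.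

Step 11
Reactants: 15 the C11–C1 epoxide of 14
Product: 16 ethyl 2-hydroxy-1,5,5-trimethyl-8-oxospiro[bicyclo[4.1.1]octane-4,2'-[1,3]dioxolane]-7-carboxylate (C6 cyclobutanone; ester on C10 syn to the C6 bridge; C1–OH anti to C10)
Conditions: BF3·OEt2 (1.1 equiv), CH2Cl2, −78 °C; sat. aq. NaHCO3
Reagents that add atoms: none
Why: BF3 binds the epoxide oxygen and the tertiary, cyclopropane-flanked C11–O bond lengthens; the external C6–C10 bond, which lies almost parallel to the developing empty orbital at C11 on the face opposite the epoxide oxygen, shifts to C11 while the C6 oxygen forms the carbonyl and gives up its silyl group as the fluoride. This is the semipinacol ring enlargement of epoxides of 1-alkenylcyclopropanol silyl ethers to 2-(1-hydroxyalkyl)cyclobutanones, a cyclopropylcarbinyl-to-cyclobutyl 1,2-shift. The cyclobutane C5–C6–C11–C10 arises by this three- to four-membered ring enlargement, and because C10 stays bonded to C5 the same new bond closes the second seven-membered ring C10–C11–C1–C2–C3–C4–C5, giving the bicyclo[4.1.1]octanone. C11 is formed with inversion, C10 entering anti to the leaving oxygen, so its configuration follows from the epoxide face set in step 10; C10 migrates with retention, which places the exo ester on the side of the C6 carbonyl bridge; C1 keeps the epoxide configuration and so ends anti to C10. The step needs migration of the external bond and not of the ring-fusion bond C5–C6: the fused ring holds C5–C6 near the nodal plane of the C11 orbital, and the push–pull pattern (silyloxy donor on C6, ester on C10) makes C6–C10 the weakest and most nucleophilic σ bond. It also needs the shift to outrun proton loss from C11 and plain opening of the cyclopropane, which the low temperature and the aligned intramolecular bond favour.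

Step 12
Reactants: 16 ethyl 2-hydroxy-1,5,5-trimethyl-8-oxospiro[bicyclo[4.1.1]octane-4,2'-[1,3]dioxolane]-7-carboxylate
Product: 17 the C1 tert-butyldimethylsilyl ether of 16
Conditions: t-BuMe2SiOTf, 2,6-lutidine, CH2Cl2, −78 → 0 °C
Reagents that add atoms: tert-butyldimethylsilyl trifluoromethanesulfonate, CC(C)(C)[Si](C)(C)OS(=O)(=O)C(F)(F)F
Why: Silylation of the hindered secondary alcohol with the silyl triflate and a non-nucleophilic base; it blocks retro-aldol cleavage of the β-hydroxy cyclobutanone across the quaternary C11 in the basic steps that follow.

Step 13
Reactants: 17 the C1 silyl ether of 16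
Product: 18 the C6 methoxymethylidene compound (enol ether at C6=C7, E/Z mixture; C10 ester, C3 dioxolane, C1 OTBS)
Conditions: Ph3PCH2OMe+ Cl−, KN(SiMe3)2, THF, 0 °C → rt
Reagents that add atoms: (methoxymethyl)triphenylphosphonium chloride, COC[P+](c1ccccc1)(c1ccccc1)c1ccccc1.[Cl-]
Why: Wittig olefination of the strained, electrophilic cyclobutanone (the ester does not react with the ylide); both α-carbons are ring-fusion carbons that do not enolise readily, and the enol ether is a base-stable masked aldehyde.

Step 14
Reactants: 18 the C6 methoxymethylidene ester
Product: 19 the C10 N-methoxy-N-methylamide (Weinreb amide) of 18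
Conditions: MeNH(OMe)·HCl, i-PrMgCl, THF, −20 → 0 °C
Reagents that add atoms: N,O-dimethylhydroxylamine hydrochloride, CNOC.Cl
Why: Aminolysis of the ester by the chloromagnesium amide (Weinreb amide formation); enol ether, ketal and silyl ether are inert, and with C6 sp2 the acyl group on C10 stays in its less hindered position syn to the C6 bridge.

Step 15
Reactants: 19 the C10 Weinreb amide
Product: 20 the C10 methyl ketone (acetyl group on C10)
Conditions: MeMgBr, THF, 0 °C; aq. NH4Cl
Reagents that add atoms: methylmagnesium bromide, C[Mg]Br
Why: Grignard addition to the Weinreb amide stops at the chelated tetrahedral intermediate and gives the methyl ketone on work-up.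

Step 16
Reactants: 20 the C10 methyl ketone
Product: 21 the C10 isopropenyl compound (C6 methoxymethylidene, C3 dioxolane, C1 OTBS)
Conditions: Ph3PCH3+ Br−, KN(SiMe3)2, THF, 0 → 40 °C
Reagents that add atoms: methyltriphenylphosphonium bromide, C[P+](c1ccccc1)(c1ccccc1)c1ccccc1.[Br-]
Why: Wittig methylenation turns the acetyl group into the isopropenyl group without the regiochemical ambiguity of a carbinol dehydration.

Step 17
Reactants: 21 the C10 isopropenyl enol ether
Product: 22 the C6 carbaldehyde with free C3 ketone (formyl group cis to the isopropenyl group on the cyclobutane; C1 OTBS)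
Conditions: TsOH·H2O (0.1 equiv), acetone/H2O 10:1, rt
Reagents that add atoms: water, O
Why: Acid hydrolysis of the enol ether and transketalisation of the dioxolane; C6 is protonated from the face turned to the four-carbon bridge because the isopropenyl group on C10 lies under the other face, so the formyl group ends cis to the isopropenyl group as the next step requires; the hindered secondary silyl ether survives catalytic acid.

Step 18
Reactants: 22 the C6 carbaldehyde
Product: 23 the tricyclic homoallylic alcohol (C7–OH, exocyclic methylene on C9, C3 ketone, C1 OTBS)
Conditions: Me2AlCl (2.5 equiv), CH2Cl2, −78 → −20 °C; aq. potassium sodium tartrate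
Reagents that add atoms: none
Why: Type-2 intramolecular carbonyl-ene reaction: the aluminium-complexed aldehyde is attacked by the CH2 terminus of the isopropenyl group (both groups are held cis-1,3 on the cyclobutane), C7–C8 forms in a six-membered ring and a methyl hydrogen moves to oxygen, leaving the exocyclic methylene; Me2AlCl also removes the proton as methane; the ring fusion at C6 and C10 is fixed by the cage.

Step 19
Reactants: 23 the tricyclic homoallylic alcohol
Product: 25 the conjugated enone (C7 ketone, C8=C9 with methyl on C9, C3 ketone, C1 OTBS), via exo-methylene ketone 24 (not isolated)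
Conditions: Dess–Martin periodinane, NaHCO3, CH2Cl2, 0 °C → rt; then DBU (0.3 equiv), rt
Reagents that add atoms: none
Why: Dess–Martin oxidation gives the β,γ-unsaturated ketone, whose doubly activated C8 hydrogens let a catalytic amidine base move the double bond into conjugation (C8=C9 is the only possible position); the β-silyloxy ketone at C3 tolerates the mild base.

Step 20
Reactants: 25 the conjugated enone silyl ether
Product: 26 the β-hydroxy ketone (C1–OH, C3 ketone, C7 enone)
Conditions: HF·pyridine, THF, 0 °C → rt
Reagents that add atoms: none
Why: Fluoride cleavage of the silyl ether under acidic, non-basic conditions, which avoids retro-aldol or elimination of the β-hydroxy ketone.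

Step 21
Reactants: 26 the β-hydroxy ketone; 27 3-methylbut-2-enal
Product: 28 the C1 3-methylbut-2-enoate with free C3 hydroxyl (C3–O trans to C1–O)
Conditions: SmI2 (0.3 equiv), 27 (8 equiv), THF, −10 °C
Reagents that add atoms: none
Why: Evans–Tishchenko reduction: the samarium-bound hemiacetal formed from the C1 hydroxyl and the aldehyde passes its hydride intramolecularly to the C3 ketone through a six-membered chair-like transition state, so the new C3–O bond ends 1,3-anti (trans across C2) to C1–O and the acyl group stays on O1; the enone has no neighbouring hydroxyl and is not reduced.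

Step 22
Reactants: 28 the C1 3-methylbut-2-enoate C3 alcohol; 29 3-methylbutanoyl chloride
Product: 30 the target diester (1R,3R,5S,6R,10R,11R in the working numbering)
Conditions: 29, DMAP, pyridine, CH2Cl2, 0 → 40 °C
Reagents that add atoms: none
Why: DMAP-catalysed acylation of the only free hydroxyl with the acid chloride; warming is needed for the neopentyl carbinol and no stereocentre is touched.

## Compound list

1 | 3-bromo-3-methylbutan-2-one | CC(=O)C(C)(C)Br | starting material
2 | [(3-bromo-3-methylbut-1-en-2-yl)oxy]trimethylsilane | C=C(O[Si](C)(C)C)C(C)(C)Br | intermediate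
3 | isoprene (2-methylbuta-1,3-diene) | CC(=C)C=C | starting material
4 | 2,2,5-trimethylcyclohept-4-en-1-one (karahanaenone) | CC1=CCC(C)(C)C(=O)CC1 | intermediate
5 | ethane-1,2-diol | OCCO | starting material
6 | 6,6,9-trimethyl-1,4-dioxaspiro[4.6]undec-8-ene | CC1=CCC(C)(C)C2(CC1)OCCO2 | intermediate
7 | 9-(6,6,9-trimethyl-1,4-dioxaspiro[4.6]undecan-8-yl)-9-borabicyclo[3.3.1]nonane (racemic trans, one enantiomer drawn) | C[C@H]1CCC2(OCCO2)C(C)(C)C[C@@H]1B3C4CCCC3CCC4 | intermediate
8 | 6,6,9-trimethyl-1,4-dioxaspiro[4.6]undecan-8-ol (racemic trans, one enantiomer drawn) | C[C@H]1CCC2(OCCO2)C(C)(C)C[C@@H]1O | intermediate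
9 | 6,6,9-trimethyl-1,4-dioxaspiro[4.6]undecan-8-one (racemic) | CC1CCC2(OCCO2)C(C)(C)CC1=O | intermediate
10 | trimethyl[(6,6,9-trimethyl-1,4-dioxaspiro[4.6]undec-8-en-8-yl)oxy]silane | CC1=C(O[Si](C)(C)C)CC(C)(C)C2(CC1)OCCO2 | intermediate
11 | 6,6,9-trimethyl-1,4-dioxaspiro[4.6]undec-9-en-8-one | CC1=CCC2(OCCO2)C(C)(C)CC1=O | intermediate
12 | tert-butyldimethyl[(6,6,9-trimethyl-1,4-dioxaspiro[4.6]undeca-7,9-dien-8-yl)oxy]silane | CC1=CCC2(OCCO2)C(C)(C)C=C1O[Si](C)(C)C(C)(C)C | intermediate
13 | ethyl diazoacetate | CCOC(=O)C=[N+]=[N-] | starting material
14 | ethyl (1R,7R,8S)-1-[(tert-butyldimethylsilyl)oxy]-2,6,6-trimethylspiro[bicyclo[5.1.0]oct-2-ene-5,2'-[1,3]dioxolane]-8-carboxylate (8-exo) | CCOC(=O)[C@H]1[C@H]2[C@]1(O[Si](C)(C)C(C)(C)C)C(C)=CCC3(OCCO3)C2(C)C | intermediate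
15 | C11–C1 epoxide of 14 (oxygen anti to C10, syn to the silyloxy group; precursor of the key step) | CCOC(=O)[C@H]1[C@H]2[C@]1(O[Si](C)(C)C(C)(C)C)[C@]3(C)O[C@@H]3CC4(OCCO4)C2(C)C | intermediate
16 | ethyl 2-hydroxy-1,5,5-trimethyl-8-oxospiro[bicyclo[4.1.1]octane-4,2'-[1,3]dioxolane]-7-carboxylate (product of the key step) | CCOC(=O)[C@H]1[C@H]2C(=O)[C@]1(C)[C@H](O)CC3(OCCO3)C2(C)C | intermediate
17 | C1 tert-butyldimethylsilyl ether of 16 | CCOC(=O)[C@H]1[C@H]2C(=O)[C@]1(C)[C@H](O[Si](C)(C)C(C)(C)C)CC3(OCCO3)C2(C)C | intermediate
18 | C6 methoxymethylidene ester (E/Z mixture) | CCOC(=O)[C@H]1[C@H]2C(=COC)[C@]1(C)[C@H](O[Si](C)(C)C(C)(C)C)CC3(OCCO3)C2(C)C | intermediate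
19 | C10 N-methoxy-N-methylamide | CON(C)C(=O)[C@H]1[C@H]2C(=COC)[C@]1(C)[C@H](O[Si](C)(C)C(C)(C)C)CC3(OCCO3)C2(C)C | intermediate
20 | C10 methyl ketone | CC(=O)[C@H]1[C@H]2C(=COC)[C@]1(C)[C@H](O[Si](C)(C)C(C)(C)C)CC3(OCCO3)C2(C)C | intermediate
21 | C10 isopropenyl enol ether | CC(=C)[C@H]1[C@H]2C(=COC)[C@]1(C)[C@H](O[Si](C)(C)C(C)(C)C)CC3(OCCO3)C2(C)C | intermediate
22 | C6 carbaldehyde, C3 ketone, C10 isopropenyl, C1 OTBS (formyl cis to isopropenyl) | CC(=C)[C@H]1[C@H]2[C@@H](C=O)[C@]1(C)[C@H](O[Si](C)(C)C(C)(C)C)CC(=O)C2(C)C | intermediate
23 | tricyclic homoallylic alcohol (C7–OH, C9 exo-methylene, C3 ketone, C1 OTBS; C7 configuration open) | CC(C)(C)[Si](C)(C)O[C@@H]1CC(=O)C(C)(C)[C@@H]2[C@H]3C(O)CC(=C)[C@@H]2[C@]31C | intermediate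
24 | exo-methylene ketone (C7 ketone, C9 exo-methylene, C3 ketone, C1 OTBS) | CC(C)(C)[Si](C)(C)O[C@@H]1CC(=O)C(C)(C)[C@@H]2[C@H]3C(=O)CC(=C)[C@@H]2[C@]31C | intermediate
25 | conjugated enone (C7 ketone, C8=C9, C3 ketone, C1 OTBS) | CC(C)(C)[Si](C)(C)O[C@@H]1CC(=O)C(C)(C)[C@@H]2[C@H]3C(=O)C=C(C)[C@@H]2[C@]31C | intermediate
26 | β-hydroxy ketone (C1–OH, C3 ketone, C7 enone) | O[C@@H]1CC(=O)C(C)(C)[C@@H]2[C@H]3C(=O)C=C(C)[C@@H]2[C@]31C | intermediate
27 | 3-methylbut-2-enal | CC(C)=CC=O | starting material
28 | C1 3-methylbut-2-enoate, C3 alcohol | CC(C)=CC(=O)O[C@@H]1C[C@@H](O)C(C)(C)[C@@H]2[C@H]3C(=O)C=C(C)[C@@H]2[C@]31C | intermediate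
29 | 3-methylbutanoyl chloride | CC(C)CC(Cl)=O | starting material
30 | target: C1 3-methylbut-2-enoate, C3 3-methylbutanoate of the tricyclic enone (1R,3R,5S,6R,10R,11R, working numbering) | CC(C)=CC(=O)O[C@@H]1C[C@@H](OC(=O)CC(C)C)C(C)(C)[C@@H]2[C@H]3C(=O)C=C(C)[C@@H]2[C@]31C | target

## Step count and least certain steps

Total: 22 steps. Longest linear sequence: 22 steps (1 → 30); 3, 5, 13, 27 and 29 are bought.

**Step 11 (key step).** The most likely failures are:
- heterolysis of the donor–acceptor bond C6–C10 with loss of the silyl group but without C–C bond formation (plain ring opening to a keto ester);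
- migration of the ring-fusion bond C5–C6, because C5 is the more electron-rich migrating carbon;
- proton loss from the C11 cation.

All three follow from the high stabilisation of the cation and the ester on the migrating carbon. Fallback, setting out from 15: buffered fluoride (Bu4NF, AcOH, THF) would deliberately open the siloxycyclopropane to the epoxy keto ester F1. KOt-Bu in t-BuOH/THF would then close the four-membered ring by intramolecular alkylation of the C10 ester enolate at C11, with the epoxide as leaving group (4-exo-tet, anti to the C11–O bond, so the same C11 and C1 configuration). The ketone enolate at C5 is unproductive and equilibrates. This anionic closure at a tertiary centre is harder than the cationic shift, which is why it is only the fallback. It returns to the route at 16.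

**Step 9.** The carbenoid may add with poor enantio- or exo/endo selectivity, or attack slowly, because C5 is next to the quaternary C4 and a bulky silyloxy group is on C6; dimerisation of 13 then competes. Fallback, setting out from 12: cyclopropanation with Rh2(OAc)4 (a more reactive, unligated carbenoid) to the racemic exo ester, then resolution on a chiral stationary phase. This gives 14 and its enantiomer F2, which is discarded, and returns to the route at 14.

**Step 10.** Oxygen may be delivered to the wrong face if the silyloxy group on C6 shields more than the cyclopropane methine; the C1 epimer of 16 would result after step 11. Fallback, setting out from 14: reagent-controlled Shi epoxidation (fructose-derived ketone catalyst, KHSO5, K2CO3 buffer, MeCN/H2O, 0 °C), with the catalyst enantiomer chosen so that its face preference matches attack anti to C10. It returns to the route at 15 and makes no new compound.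

**Step 13.** The ylide may add slowly to the carbonyl on the one-carbon bridge, which is flanked by the ester on C10 on one face and by the C4 methyl and the C1 silyl ether on the other; prolonged exposure to base would then epimerise C10. Fallback, setting out from 17: addition of the small carbanion LiCH(OMe)SiMe3 (from methoxymethyltrimethylsilane and s-BuLi, THF, −78 °C) to the cyclobutanone gives the β-hydroxysilane F3. Peterson elimination with KH then returns to the route at 18.

**Step 21.** Hemiacetal formation between the hindered C1 hydroxyl and a conjugated, less electrophilic aldehyde may be slow, so that retro-aldol cleavage across C1–C2 or conjugate addition to the enal competes. Fallback, setting out from 26: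
- Evans–Tishchenko reduction with acetaldehyde (SmI2 cat.) gives the C1 acetate C3 alcohol F4.
- Et3SiOTf/2,6-lutidine gives the C3 triethylsilyl ether F5.
- K2CO3/MeOH removes the acetate to give the C1 alcohol F6.
- 3-Methylbut-2-enoic acid, DCC and DMAP give the C1 3-methylbut-2-enoate F7.
- HF·pyridine removes the silyl group and returns to the route at 28.

**Step 2.** Bond formation with the opposite orientation of the two partners would give the 2,2,4-trimethyl isomer, and an open-chain diene captures the cation less efficiently than a cyclic one. Fallback, not using 1–3 and setting out from commercial racemic linalool F8: NBS (CH2Cl2, 0 °C) gives the bromo ether 2-(2-bromopropan-2-yl)-5-methyl-5-vinyloxolane F9. Heating in 2,4,6-collidine (about 170 °C) eliminates HBr to the enol ether 2-methyl-5-(propan-2-ylidene)-2-vinyloxolane F10, which undergoes Claisen rearrangement in the same pot. This returns to the route at 4 with the connectivity fixed by the sigmatropic shift.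

## Further compounds

F1 | step 11 | ethyl 2-[(ring-opened) 2-oxo epoxy cycloheptyl]acetate: C10H2–CO2Et on C5, C6 ketone, C11–C1 epoxide, C3 dioxolane | CCOC(=O)C[C@H]1C(=O)[C@]2(C)O[C@@H]2CC3(OCCO3)C1(C)C
F2 | step 9 | enantiomer of 14 | CCOC(=O)[C@@H]1[C@@H]2[C@@]1(O[Si](C)(C)C(C)(C)C)C(C)=CCC3(OCCO3)C2(C)C
F0 | step 10 | none | none
F3 | step 13 | β-hydroxysilane: C6 carbinol bearing CH(OMe)SiMe3 (new centres as mixture), C10 ester, C1 OTBS, C3 dioxolane | CCOC(=O)[C@H]1[C@H]2C(O)(C(OC)[Si](C)(C)C)[C@]1(C)[C@H](O[Si](C)(C)C(C)(C)C)CC3(OCCO3)C2(C)C
F4 | step 21 | C1 acetate, C3 alcohol of the tricyclic enone | CC(=O)O[C@@H]1C[C@@H](O)C(C)(C)[C@@H]2[C@H]3C(=O)C=C(C)[C@@H]2[C@]31C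
F5 | step 21 | C1 acetate, C3 triethylsilyl ether | CC(=O)O[C@@H]1C[C@@H](O[Si](CC)(CC)CC)C(C)(C)[C@@H]2[C@H]3C(=O)C=C(C)[C@@H]2[C@]31C
F6 | step 21 | C1 alcohol, C3 triethylsilyl ether | O[C@@H]1C[C@@H](O[Si](CC)(CC)CC)C(C)(C)[C@@H]2[C@H]3C(=O)C=C(C)[C@@H]2[C@]31C
F7 | step 21 | C1 3-methylbut-2-enoate, C3 triethylsilyl ether | CC(C)=CC(=O)O[C@@H]1C[C@@H](O[Si](CC)(CC)CC)C(C)(C)[C@@H]2[C@H]3C(=O)C=C(C)[C@@H]2[C@]31C
F8 | step 2 | linalool (3,7-dimethylocta-1,6-dien-3-ol, racemic) | CC(C)=CCCC(C)(O)C=C
F9 | step 2 | 2-(2-bromopropan-2-yl)-5-methyl-5-vinyloxolane | CC1(C=C)CCC(O1)C(C)(C)Br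
F10 | step 2 | 2-methyl-5-(propan-2-ylidene)-2-vinyloxolane | CC(C)=C1CCC(C)(C=C)O1
A1 | alternative 1 | 11-methylene bicyclo[3.1.1]heptenone with the (E)-β-(4-methoxybenzyloxy) enone chain on C5 | COc1ccc(cc1)CO/C=C/C(=O)C(C)(C)[C@@H]2[C@H]3C(=O)C=C(C)[C@@H]2C3=C
A2 | alternative 1 | tricyclic enone with C3 ketone and C1 4-methoxybenzyl ether | COc1ccc(cc1)CO[C@@H]2CC(=O)C(C)(C)[C@@H]3[C@H]4C(=O)C=C(C)[C@@H]3[C@]42C
A3 | alternative 2 | (2E,6E)-dienoyl chloride with C1 silyl ether and C3 isopropyl ketone | CC(C)C(=O)C[C@@H](O[Si](C)(C)C(C)(C)C)/C(C)=C/CC/C(C)=C/C(Cl)=O
A4 | alternative 2 | 2,7-dimethyl-7-(silyloxy-oxoalkyl)bicyclo[3.1.1]hept-2-en-6-one | CC(C)C(=O)C[C@@H](O[Si](C)(C)C(C)(C)C)[C@@]1(C)[C@@H]2CC=C(C)[C@H]1C2=O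
A5 | alternative 3 | tricyclic 1,2-bis(trimethylsilyloxy)alkene (C1=C3, six-membered bridge) | C[Si](C)(C)OC1=C(O[Si](C)(C)C)C(C)(C)[C@@H]2[C@H]3CC=C(C)[C@@H]2[C@]31C
A6 | alternative 3 | tricyclic 1,3-diketone (C1 and C3 ketones, C7 methylene) | O=C1CC(=O)C(C)(C)[C@@H]2[C@H]3CC=C(C)[C@@H]2[C@]31C
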